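**Retrosynthetic overview**

1. Daucane numbering is used (ring A = C1–C5, ring B = C1, C5–C10; target 1R,2R,4R,5S,6S, trans-fused). The O2 angelate is attached last; the O6 p-methoxybenzoate and the free O4–H are released together by oxidative opening of a p-methoxybenzylidene acetal spanning O4 and O6.
2. Ring B is cut at C1–C10 and C8=C9. The enabling feature is the homoallylic quaternary carbon: C1 (CH3, flanked by C2–O and C5) is joined through C10H2 to the trisubstituted C9=C8(CH3) olefin, and C8 reaches back to C1 through C7–C6–C5. Hence C10–C9 is vinyltriphenylphosphonium, C1 a tertiary radical released from a C–B bond, and C8 a methyl ketone.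
3. The precursor is a monocyclic ring-A boronate. One copper-catalysed conjugate borylation/aldol event sets C1 (boron), C5 and C6 from the purchased C2 stereocentre; i-Pr addition to the C4 ketone then sets C4.
4. Ring order: ring A (purchased) → O4/O6 1,3-dioxane (temporary ring and latent anisoate) → ring B (key step) → dioxane opened.

Key step: step 9

Remark: α is the face of ring A that carries O2 (in the target also O4, C6 and the C1 methyl); β is the opposite face (H2, H5, i-Pr, C10).

**Route**

Step 1
Reactants: 1 (R)-4-[(tert-butyldimethylsilyl)oxy]cyclopent-2-en-1-one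
Product: 3 (3R,4R)-4-[(tert-butyldimethylsilyl)oxy]-3-methyl-1-[(trimethylsilyl)oxy]cyclopent-1-ene, via lithium enolate 2 (not isolated)
Conditions: Me2CuLi (MeLi, CuI), Et2O, −78 °C; then Me3SiCl, Et3N, −78 → 0 °C
Reagents that add atoms: lithium dimethylcuprate [Li+].C[Cu-]C; chlorotrimethylsilane C[Si](C)(C)Cl
Why: Cuprate 1,4-addition occurs anti to the C2 silyl ether (the new C1 centre is erased in step 2) and O-silylation traps the regiodefined enolate: conjugate addition with enolate trapping.

Step 2
Reactants: 3 (3R,4R)-4-[(tert-butyldimethylsilyl)oxy]-3-methyl-1-[(trimethylsilyl)oxy]cyclopent-1-ene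
Product: 4 (R)-4-[(tert-butyldimethylsilyl)oxy]-3-methylcyclopent-2-en-1-one
Conditions: Pd(OAc)2 (1.05 equiv), MeCN, 23 °C
Reagents that add atoms: none
Why: Saegusa–Ito oxidation: the divalent palladium enolate formed from the silyl enol ether undergoes β-hydride elimination toward C1, giving the β-methyl enone with the C2 stereocentre untouched.

Step 3
Reactants: 5 ethyl 2-(2-methyl-1,3-dioxolan-2-yl)acetate
Product: 6 2-(2-methyl-1,3-dioxolan-2-yl)acetaldehyde
Conditions: i-Bu2AlH (1.05 equiv), CH2Cl2, −78 °C; aq. Rochelle salt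
Reagents that add atoms: none
Why: Partial reduction of an ester: the tetrahedral aluminium hemiacetal is stable at −78 °C and releases the aldehyde only on work-up; no stereocentre is formed.

Step 4
Reactants: 4 (R)-4-[(tert-butyldimethylsilyl)oxy]-3-methylcyclopent-2-en-1-one; 6 2-(2-methyl-1,3-dioxolan-2-yl)acetaldehyde
Product: 8 boryl aldol adduct (C4 ketone; C1: Bpin β and CH3 α; C2-OTBS α; C5 side chain α; C5/C6 anti), via boron enolate 7 (not isolated)
Conditions: CuCl (5 mol%), 1,3-dimesitylimidazolium chloride (5 mol%), NaOt-Bu (10 mol%), B2pin2 (1.1 equiv), THF, 23 °C; then 6, −78 → 0 °C; aq. NH4Cl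
Reagents that add atoms: bis(pinacolato)diboron CC1(C)OB(OC1(C)C)B1OC(C)(C)C(C)(C)O1
Why: The monovalent copper boryl adds to C1 anti to the C2 silyl ether, σ-bond metathesis with B2pin2 gives boron enolate 7, and 7 adds to aldehyde 6 through a chair Zimmerman–Traxler transition state on the α face opposite the bulky Bpin (C5), with the anti sense expected of a cyclic E-enolate (C6): copper-catalysed conjugate borylation with in situ aldol trapping.

Step 5
Reactants: 8 boryl aldol adduct
Product: 9 tertiary alcohol (C4: OH α and i-Pr β)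
Conditions: i-PrMgCl (3 equiv), CeCl3 (3 equiv), THF, −78 → −20 °C; aq. NH4Cl
Reagents that add atoms: isopropylmagnesium chloride CC(C)[Mg]Cl
Why: Organocerium 1,2-addition: the weakly basic isopropylcerium reagent (first equivalent consumed by the C6 hydroxyl) should add without enolisation, retro-aldol or attack at the hindered boronate, on the β face anti to the adjacent C5 side chain and the C2 silyl ether, so the new C4 hydroxyl is α (cis to C6).

Step 6
Reactants: 9 tertiary alcohol
Product: 10 keto diol (C8 methyl ketone; O4–H and O6–H free)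
Conditions: PPTS (0.2 equiv), acetone/H2O (10:1), 50 °C
Reagents that add atoms: water O
Why: Acid-catalysed ketal hydrolysis unmasks the C8 methyl ketone under conditions that the silyl ether, the pinacol boronate and the β-hydroxy ketone should tolerate; no stereocentre is touched.

Step 7
Reactants: 10 keto diol; 11 4-methoxybenzaldehyde dimethyl acetal
Product: 12 O4/O6-(4-methoxybenzylidene) acetal boronate
Conditions: PPTS (0.1 equiv), CH2Cl2, 4 Å MS, 23 °C
Reagents that add atoms: none
Why: Acid-catalysed transacetalisation of the cis-disposed O4–H/O6–H 1,3-diol gives the cis-fused 1,3-dioxane under thermodynamic control (i-Pr, C1, C7 and the aryl group at the new acetal carbon all equatorial); the acetal masks both hydroxyls, holds C1 and C7 gauche for ring closure and carries the future anisoyl carbon.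

Step 8
Reactants: 12 O4/O6-(4-methoxybenzylidene) acetal boronate
Product: 13 potassium trifluoroborate (BF3K on C1, β)
Conditions: KHF2 (4 equiv, aq.), MeOH, 0 → 23 °C, short contact; precipitation from acetone/Et2O
Reagents that add atoms: potassium hydrogen difluoride F.[F-].[K+]
Why: Boronate-to-trifluoroborate exchange gives the oxidisable tertiary radical precursor with retention at C1; brief contact at 0 °C should spare the acetal and the silyl ether.

Step 9
Reactants: 13 potassium trifluoroborate; 14 vinyltriphenylphosphonium bromide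
Product: 16 tricyclic O4/O6-(4-methoxybenzylidene) acetal of the trans-fused hydroazulene (C1: C10 β and CH3 α; C2-OTBS), via phosphonium ylide 15 (not isolated)
Conditions: [Ir(dF(CF3)ppy)2(bpy)]PF6 (2 mol%), 14 (1.5 equiv), KF (3 equiv), MeCN/DMF (4:1), blue LEDs (450 nm), 23 °C, degassed
Reagents that add atoms: none
Why: Proposed new method: the excited trivalent iridium photocatalyst oxidises trifluoroborate 13 to the tertiary C1 radical (fluoride takes up the BF3), which adds to the terminal carbon of 14 (C1–C10); the α-phosphonio radical is reduced by the divalent iridium species to ylide 15, which olefinates the C8 methyl ketone (C8=C9) with loss of Ph3P=O. The closest known reaction types are the photoredox Giese addition of tertiary alkyltrifluoroborates to electron-poor alkenes and the radical–polar crossover olefination in which a radical adds to a vinylphosphonium salt and the resulting ylide undergoes a Wittig reaction, here made intramolecular. Ring B closes as a seven-membered ring by intramolecular Wittig olefination of a ketone, the ring olefin necessarily having C7 and C10 cis, to give the trans-fused bicycle. The only new stereocentre is the quaternary C1: the planar radical is attacked on its β face, anti to the C2 silyl ether and the C5–C6 bond of the cis-fused dioxane that flank it on the α face, so C10 ends trans to C6 and the methyl cis to O2. The step needs the radical to choose 14 over the internal ketone and the ylide to choose the ketone: 5-exo addition of the C1 radical to the C8 carbonyl is reversible, the electrophilic α-phosphonio radical should not add to a second 14, no O–H is present to protonate the ylide, and the equatorial C1 and C7 on the dioxane chair hold C9 within reach of C8.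

Step 10
Reactants: 16 tricyclic acetal
Product: 17 6-O-(4-methoxybenzoyl)-2-O-TBS triol (O4–H free)
Conditions: DDQ (1.5 equiv), CH2Cl2/pH 7 buffer (10:1), 0 → 23 °C
Reagents that add atoms: water O
Why: Oxidative opening of a p-methoxybenzylidene acetal: DDQ abstracts hydride from the acetal C–H, water adds to the 2-aryl-1,3-dioxan-2-ylium ion, and the hemiorthoester should collapse to the ester of the secondary O6, releasing the more basic and more hindered tertiary O4–H (an O4 ester, if formed, should shift to O6 by 1,3-acyl transfer).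

Step 11
Reactants: 17 6-O-(4-methoxybenzoyl)-2-O-TBS triol
Product: 18 6-O-(4-methoxybenzoyl) triol (O2–H and O4–H free)
Conditions: HF·pyridine, pyridine, THF, 0 → 23 °C
Reagents that add atoms: none
Why: Fluoride-mediated desilylation under buffered conditions should cleave the secondary silyl ether without acyl migration or loss of the tertiary alcohol.

Step 12
Reactants: 18 6-O-(4-methoxybenzoyl) triol; 19 angelic acid
Product: 21 CNP0204191.1 (target), via mixed anhydride 20 (not isolated)
Conditions: 19, 2,4,6-Cl3C6H2COCl, Et3N, toluene, 23 °C; then 18, 80 °C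
Reagents that add atoms: none
Why: Yamaguchi-type esterification: the 2,4,6-trichlorobenzoyl mixed anhydride acylates the hindered secondary C2 hydroxyl thermally without DMAP or strong base, which should keep the Z geometry (no tiglate) and leave the tertiary C4 hydroxyl untouched.

**Compound list**

1 | (R)-4-[(tert-butyldimethylsilyl)oxy]cyclopent-2-en-1-one | O=C1C=C[C@H](O[Si](C)(C)C(C)(C)C)C1 | starting material
2 | lithium (3R,4R)-4-[(tert-butyldimethylsilyl)oxy]-3-methylcyclopent-1-en-1-olate | [Li+].[O-]C1=C[C@@H](C)[C@H](O[Si](C)(C)C(C)(C)C)C1 | intermediate (not isolated)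
3 | (3R,4R)-4-[(tert-butyldimethylsilyl)oxy]-3-methyl-1-[(trimethylsilyl)oxy]cyclopent-1-ene | C[Si](C)(C)OC1=C[C@@H](C)[C@H](O[Si](C)(C)C(C)(C)C)C1 | intermediate
4 | (R)-4-[(tert-butyldimethylsilyl)oxy]-3-methylcyclopent-2-en-1-one | O=C1C=C(C)[C@H](O[Si](C)(C)C(C)(C)C)C1 | intermediate
5 | ethyl 2-(2-methyl-1,3-dioxolan-2-yl)acetate | CCOC(=O)CC1(C)OCCO1 | starting material
6 | 2-(2-methyl-1,3-dioxolan-2-yl)acetaldehyde | O=CCC1(C)OCCO1 | intermediate
7 | pinacolboron enolate of the β-boryl ketone (O-Bpin on C4; C-Bpin β on C1; OTBS α on C2) | CC1(C)OB(OC2=C[C@@](C)(B3OC(C)(C)C(C)(C)O3)[C@H](O[Si](C)(C)C(C)(C)C)C2)OC1(C)C | intermediate (not isolated)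
8 | boryl aldol adduct: 4-(TBSO)-2-[1-hydroxy-2-(2-methyl-1,3-dioxolan-2-yl)ethyl]-3-methyl-3-(pinacolboryl)cyclopentan-1-one; Bpin β; CH3, OTBS and side chain α; C5/C6 anti | O=C1[C@H]([C@@H](O)CC2(C)OCCO2)[C@@](C)(B3OC(C)(C)C(C)(C)O3)[C@H](O[Si](C)(C)C(C)(C)C)C1 | intermediate
9 | tertiary alcohol: as 8 with C4(OH)(i-Pr), OH α and i-Pr β | O[C@]1(C(C)C)[C@H]([C@@H](O)CC2(C)OCCO2)[C@@](C)(B3OC(C)(C)C(C)(C)O3)[C@H](O[Si](C)(C)C(C)(C)C)C1 | intermediate
10 | keto diol: as 9 with the dioxolane hydrolysed to the C8 methyl ketone | O[C@]1(C(C)C)[C@H]([C@@H](O)CC(C)=O)[C@@](C)(B2OC(C)(C)C(C)(C)O2)[C@H](O[Si](C)(C)C(C)(C)C)C1 | intermediate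
11 | 4-methoxybenzaldehyde dimethyl acetal | COC(OC)c1ccc(OC)cc1 | starting material
12 | O4/O6-(4-methoxybenzylidene) acetal of 10 (aryl equatorial; Bpin β on C1) | COc1ccc(cc1)[C@@H]2O[C@@]3(C(C)C)C[C@@H](O[Si](C)(C)C(C)(C)C)[C@](C)(B4OC(C)(C)C(C)(C)O4)[C@H]3[C@H](CC(C)=O)O2 | intermediate
13 | potassium trifluoroborate corresponding to 12 | COc1ccc(cc1)[C@@H]2O[C@@]3(C(C)C)C[C@@H](O[Si](C)(C)C(C)(C)C)[C@](C)([B-](F)(F)F)[C@H]3[C@H](CC(C)=O)O2.[K+] | intermediate
14 | vinyltriphenylphosphonium bromide | C=C[P+](c1ccccc1)(c1ccccc1)c1ccccc1.[Br-] | starting material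
15 | phosphonium ylide (C1–C10H2–C9H(−)–P(+)Ph3 with the C8 ketone intact; C10 β on C1) | COc1ccc(cc1)[C@@H]2O[C@@]3(C(C)C)C[C@@H](O[Si](C)(C)C(C)(C)C)[C@](C)(C[CH-][P+](c4ccccc4)(c4ccccc4)c4ccccc4)[C@H]3[C@H](CC(C)=O)O2 | intermediate (not isolated)
16 | tricyclic acetal: 2-O-TBS-4,6-O-(4-methoxybenzylidene)dauc-8-ene-2,4,6-triol | COc1ccc(cc1)[C@@H]2O[C@@]3(C(C)C)C[C@@H](O[Si](C)(C)C(C)(C)C)[C@]4(C)CC=C(C)C[C@H](O2)[C@@H]34 | intermediate
17 | 6-O-(4-methoxybenzoyl)-2-O-TBS-dauc-8-ene-2,4,6-triol | CC(C)(C)[Si](C)(C)O[C@@H]1C[C@@](O)(C(C)C)[C@@H]2[C@@H](OC(=O)c3ccc(OC)cc3)CC(C)=CC[C@]21C | intermediate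
18 | 6-O-(4-methoxybenzoyl)dauc-8-ene-2,4,6-triol | O[C@@H]1C[C@@](O)(C(C)C)[C@@H]2[C@@H](OC(=O)c3ccc(OC)cc3)CC(C)=CC[C@]21C | intermediate
19 | angelic acid, (Z)-2-methylbut-2-enoic acid | C/C=C(/C)C(=O)O | starting material
20 | angelic 2,4,6-trichlorobenzoic anhydride | C/C=C(/C)C(=O)OC(=O)c1c(Cl)cc(Cl)cc1Cl | intermediate (not isolated)
21 | CNP0204191.1: (1R,2R,4R,5S,6S)-2-angeloyloxy-4-hydroxy-6-(4-methoxybenzoyloxy)dauc-8-ene | C/C=C(/C)C(=O)O[C@@H]1C[C@@](O)(C(C)C)[C@@H]2[C@@H](OC(=O)c3ccc(OC)cc3)CC(C)=CC[C@]21C | target

**Step count and risks**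

Total steps: 12. Longest linear sequence: 11 (steps 1, 2, 4–12; step 3 is a one-step side branch).

Steps most likely to fail:

Step 9 (Proposed new method). The ylide may be protonated or captured by boron Lewis acid before it reaches the ketone, reduction of the α-phosphonio radical may be slow so that hydrogen abstraction wins, or the β-face preference at the C1 radical may be eroded. The fallback uses known chemistry and sets out from 13. Photoredox radical allylation with allyl phenyl sulfone ([Ir(dF(CF3)ppy)2(bpy)]PF6, blue LEDs) should give the C1-allyl ketone F1 under the same facial control. Wittig methylenation of the C8 ketone (Ph3P=CH2, THF) gives the diene F2. Ring-closing metathesis with the second-generation Grubbs catalyst (CH2Cl2, 40 °C) then closes ring B between the allyl group and the 1,1-disubstituted alkene, coming back to the route at 16.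

Step 5. Enolisation, β-hydride reduction of the hindered ketone, retro-aldol cleavage of the C6 alkoxide or attack at boron may outcompete addition. The fallback sets out from 8: the smaller, less basic sp2 reagent made from CH2=C(CH3)MgBr and CeCl3 adds to give the isopropenyl carbinol F4, and hydrogenation of its 1,1-disubstituted alkene ((Ph3P)3RhCl, H2) comes back to the route at 9.

Step 10. The hemiorthoester may collapse toward the O4 ester, or DDQ may over-oxidise at the allylic positions. The fallback sets out from 16: transacetalisation (PPTS, MeOH, 40 °C) removes the acetal to give the diol F3, and selective acylation of its secondary C6 hydroxyl with 4-methoxybenzoyl chloride (pyridine, DMAP, 0 °C; tertiary O4–H inert) comes back to the route at 17.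

**Further compounds**

F1 | step 9 | C1-allyl ketone (allyl β on C1; acetal, OTBS and C8 ketone as in 13) | COc1ccc(cc1)[C@@H]2O[C@@]3(C(C)C)C[C@@H](O[Si](C)(C)C(C)(C)C)[C@](C)(CC=C)[C@H]3[C@H](CC(C)=O)O2
F2 | step 9 | diene (F1 with the C8 ketone converted to C8(CH3)=CH2) | COc1ccc(cc1)[C@@H]2O[C@@]3(C(C)C)C[C@@H](O[Si](C)(C)C(C)(C)C)[C@](C)(CC=C)[C@H]3[C@H](CC(C)=C)O2
F3 | step 10 | 2-O-TBS-dauc-8-ene-2,4,6-triol (O4–H and O6–H free) | CC(C)(C)[Si](C)(C)O[C@@H]1C[C@@](O)(C(C)C)[C@@H]2[C@@H](O)CC(C)=CC[C@]21C
F4 | step 5 | isopropenyl carbinol (9 with prop-1-en-2-yl in place of i-Pr at C4) | O[C@]1(C(C)=C)[C@H]([C@@H](O)CC2(C)OCCO2)[C@@](C)(B3OC(C)(C)C(C)(C)O3)[C@H](O[Si](C)(C)C(C)(C)C)C1
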